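(The runs come from a simulation for substances that don't exist; the scatter is artificial.)

The ratio I started from was usable partner over substrate, u: the partner charge less the protic impurity, which I assumed takes partner one to one, divided by the substrate charge. For the teal flask it is 1.00, the symmetric case, so on my count neither side is the limiting reagent.

common to all: substrate 0.49 M
- teal: partner 0.539 M; protic impurity 0.049 M; the very flask that is asked about, followed so far
- violet: partner 0.27 M; protic impurity 0.049 M; run made earlier
- flask: partner 0.539 M; protic impurity 0.0490 M; time 20 h

| run | time / h | target / % | substrate / % |
|---|---|---|---|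
| teal | 1.00 | 5 | 81 |
| teal | 1.50 | 9 | 74 |
| teal | 2.50 | 18 | 64 |
| teal | 4.00 | 19 | 53 |
| teal | 8.00 | 24 | 34 |
| teal | 12.0 | 30 | 28 |
| violet | 0.667 | 2 | 92 |
| violet | 1.33 | 5 | 86 |
| violet | 2.00 | 7 | 82 |
| violet | 2.50 | 6 | 77 |
| violet | 3.00 | 11 | 75 |
| violet | 4.00 | 10 | 70 |

(each reading ± 1.5 percentage points)

- summer: change nothing and wait 20 h more
- spring: at 20 h add partner, 100% of the amount charged, then wait 20 h
- dawn: at 20 h add substrate, 50.0% of the amount charged, then wait 20 h
- dusk: at 20 h take out 90% of the target then present, then wait 20 h

- removed target is counted in
- the numbers in the tables scatter by 1.5 percentage points (one standard deviation)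
- additions bring no volume worth counting

* target, in percent of the substrate first charged, at 20 h
* what to do for the largest gain in target; "none" if nothing gains more than 2 percentage points (summer / spring / dawn / dusk / none)
* target present, with what was taken out counted in, in percent of the substrate first charged, after summer
* target present, with what was taken out counted in, in percent of the substrate first charged, after dawn

At 2.50 h, the violet run had lost 0.639 of teal's substrate loss on 0.501 of teal's partner, so I took the loss as second order. With u at the symmetric value, the fraction of substrate left in teal is then one over one plus κt. Teal's last reading gave κ = 0.214 h⁻¹, so the fraction left at 20 h came to 0.189. The selectivity, target per substrate lost, read 0.417 at that reading, which put teal's target at 0.338 of the charge.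

That selectivity was the weak link, since it rested on one reading. Pooling teal's last 3 readings gave 0.395, and I committed to 0.320. For the options, I multiplied the two remaining fractions: spring's product came out larger than dawn's, so I chose spring.

The forecast gave 33%, a little above my figure, with spring, 36.5% after summer and 39.5% after dawn: “Spring narrowly beats dawn, though this is close to a tie.”

The flask gave 31.8%, 34.3% after summer and 36.5% after dawn; the best option was spring, gaining 11 percentage points against 4.7 points for dawn.

    intermediate A → intermediate C (k = 0.0120 min⁻¹)
    substrate + partner ⇌ intermediate A (K = 1.30 M⁻¹, k = 0.00370 M⁻¹ min⁻¹)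
    partner + intermediate C → side product (k = 0.00820 M⁻¹ min⁻¹)
    partner + protic impurity → quenched reagent (k = 0.0540 M⁻¹ min⁻¹)
    substrate + partner → target (k = 0.00280 M⁻¹ min⁻¹)
    substrate ⇌ intermediate B (K = 0.730, k = 4.10 × 10⁻⁴ min⁻¹)

At 20.0 h, the flask had spent 0.860 of its usable partner, counted against the substrate charge, and had lost 78.9% of its substrate. In the neighbour flask charged with 0.22 M of partner, u is 0.349, which is less than the 51.3% of substrate it lost. Taking u as the amount reacted and multiplying by the pooled selectivity gives 0.138. That neighbour flask gave 14.2% of target, with 5.2% of its partner left.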